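The aryl ester C–O bond between rings A and B is cut first. Everything then rests on taking ring A apart into an open-chain diazo enone and methoxyacetylene. The key step exploits the ring A pattern: free OH on C2, OMe on C4, H on C3 and C5, propyl on C6, carboxyl on C1. In one operation light expels N2 and the alkenyl group shifts (C5–C6). The resulting ester-bearing vinylketene takes up the alkyne (C2–C3, C4–C5), and a 6-electron closure (C1–C2) delivers the arene with its two oxygens already differentiated. The precursor is a benzyl (E)-hex-2-enoate carrying a diazoacetyl group on C3.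

Key step: step 5

Remark on the chemistry: the target has no stereocentre, so the only stereochemical element is the E alkene set in step 1. Counting the 1,2-shift, the key step makes four ring A bonds (C5–C6, C2–C3, C4–C5, C1–C2) and breaks two bonds of the precursor (C6–C2 and C2–C5).

Step 1
Reactants: 1 hexan-2-one (excess); 2 glyoxylic acid (used as the monohydrate)
Product: 4 (E)-3-acetylhex-2-enoic acid, via aldol adduct 3 (not isolated)
Conditions: 85% H3PO4, 80 °C
Reagents that add atoms: none
Why: This is an acid-catalysed crossed aldol condensation in which H3PO4 enolises 1 towards the more substituted C3, the enol adds to the non-enolisable aldehyde of 2, and loss of water from 3 should give the acid with acetyl and carboxyl trans (E), as the protocol does with butanone, provided heating is kept short so that the alkene does not isomerise and lactolise.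

Step 2
Reactants: 4 (E)-3-acetylhex-2-enoic acid; 5 benzyl bromide
Product: 6 benzyl (E)-3-acetylhex-2-enoate
Conditions: KHCO3, DMF, rt
Reagents that add atoms: benzyl bromide 5, BrCc1ccccc1 (listed as reactant)
Why: SN2 O-alkylation of the potassium carboxylate should work because the weak base KHCO3 leaves the base-sensitive ene-keto ester and its E geometry untouched.

Step 3
Reactants: 6 benzyl (E)-3-acetylhex-2-enoate
Product: 9 benzyl (E)-3-(diazoacetyl)hex-2-enoate, via lithium enolate 7 (not isolated), via trifluoroacetyl diketone 8 (not isolated)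
Conditions: 6 added to LiN(SiMe3)2, THF, −78 °C; CF3CO2CH2CF3, −78 °C; aq. HCl work-up; crude 8, 4-AcNHC6H4SO2N3, Et3N, H2O (1 equiv), MeCN, rt
Reagents that add atoms: 4-acetamidobenzenesulfonyl azide, CC(=O)Nc1ccc(cc1)S(=O)(=O)N=[N+]=[N-] (N2 of 9); 2,2,2-trifluoroethyl trifluoroacetate, O=C(OCC(F)(F)F)C(F)(F)F (CF3CO of 8 only); LiN(SiMe3)2, [Li+].C[Si](C)(C)[N-][Si](C)(C)C (Li of 7 only)
Why: In this detrifluoroacetylative diazo transfer (Regitz type) the methyl group is the only enolisable site of the ketone, Claisen trifluoroacetylation makes it acidic enough for Et3N-mediated N2 transfer, and the CF3CO group is then cleaved, which avoids diazomethane, a dipole that would add across the acceptor alkene.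

Step 4
Reactants: 10 chloroacetaldehyde dimethyl acetal (2-chloro-1,1-dimethoxyethane)
Product: 13 methoxyacetylene, via chlorovinyl ether 11 (not isolated), via sodium methoxyacetylide 12 (not isolated)
Conditions: NaNH2 (3 equiv), liq. NH3, −33 °C; NH3 evaporated; cold sat. aq. NaCl; distilled into a −78 °C trap, kept as a cold ClCH2CH2Cl solution
Reagents that add atoms: sodium amide, [Na+].[NH2-] (Na of 12 only)
Why: Double base-induced elimination (MeOH, then HCl) is the standard route from chloroacetals to alkoxyacetylenes, and the third equivalent of base holds the volatile product as its acetylide until the cold quench.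

Step 5
Reactants: 9 benzyl (E)-3-(diazoacetyl)hex-2-enoate; 13 methoxyacetylene (excess)
Product: 18 benzyl 2-hydroxy-4-methoxy-6-propylbenzoate, via vinylketene 14 (not isolated), via vinylcyclobutenone 15 (not isolated), via dienylketene 16 (not isolated), via cyclohexadienone 17 (not isolated)
Conditions: hν (254 nm, quartz, sealed), ClCH2CH2Cl, 0–5 °C; then vented, 80 °C
Reagents that add atoms: none
Why: Light expels N2 from 9 and the alkenyl group migrates to the former diazo carbon (photochemical Wolff rearrangement, new bond C5–C6), giving vinylketene 14, whose electrophilic carbonyl carbon is attacked by the unsubstituted, nucleophilic carbon of 13 in a polarised [2+2] cycloaddition (bonds C2–C3 and C4–C5) that leads to cyclobutenone 15. Light or the final heating opens 15 by 4-electron electrocyclic cleavage of the old C2–C5 bond to dienylketene 16, and ring A, the only ring formed, closes by 6-electron electrocyclisation of the ketene carbon onto the ester-bearing alkene carbon (bond C1–C2), after which dienone 17 enolises to the phenol. The closest known reaction is the Danheiser benzannulation in its diazo ketone form, established for diazo enones and alkoxyacetylenes; the conjugated ester is an extra acceptor on an otherwise standard substrate and should make the ketene still more electrophilic. The regioselectivity needed, OMe on C4 meta to the new OH on C2 and H on C3 between them, is secured by the matched polarity of ketene and ynol ether. The E geometry of 9 holds the ester away from the ketene, so closure through the ester oxygen is not possible, and it puts only H on the inner side of C1 in the ring closure. No stereocentre remains, since the sp3 carbons of 15 and 17 vanish on ring opening and tautomerisation, and the chelated OH of 18 is a poor trap for further ketene.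

Step 6
Reactants: 18 benzyl 2-hydroxy-4-methoxy-6-propylbenzoate
Product: 19 2-hydroxy-4-methoxy-6-propylbenzoic acid
Conditions: H2 (1 atm), 10% Pd/C, EtOAc, rt
Reagents that add atoms: none
Why: Catalytic hydrogenolysis of the benzylic C–O bond frees the acid without heat, acid or base, any of which could decarboxylate this electron-rich salicylic acid.

Step 7
Reactants: 20 5-bromo-1,2,3-trimethoxybenzene; 21 pentylmagnesium bromide
Product: 22 1,2,3-trimethoxy-5-pentylbenzene
Conditions: Ni(dppp)Cl2 (cat., dppp = 1,3-bis(diphenylphosphino)propane), Et2O–THF, reflux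
Reagents that add atoms: pentylmagnesium bromide 21, CCCCC[Mg]Br (listed as reactant)
Why: In this Kumada–Tamao–Corriu cross-coupling the chelating diphosphine favours reductive elimination, so the primary alkyl group should transfer without β-hydride loss or isomerisation, and the aryl methyl ethers are inert.

Step 8
Reactants: 22 1,2,3-trimethoxy-5-pentylbenzene
Product: 23 5-pentylbenzene-1,2,3-triol
Conditions: BBr3, CH2Cl2, −78 °C to rt; H2O; handled under N2
Reagents that add atoms: none
Why: In this Lewis acid ether cleavage each OMe binds BBr3, bromide removes the methyl group by SN2, and hydrolysis of the aryl borates frees the triol, which carries no other reactive group.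

Step 9
Reactants: 23 5-pentylbenzene-1,2,3-triol
Product: 24 2,2-diphenyl-6-pentyl-1,3-benzodioxol-4-ol
Conditions: Ph2CCl2, Ph2O, 175 °C, N2
Reagents that add atoms: dichlorodiphenylmethane, ClC(Cl)(c1ccccc1)c1ccccc1
Why: In this catechol ketalisation with a gem-dichloride only two neighbouring oxygens can span the five-membered dioxole, and because 23 is symmetric both possible pairs give the same phenol with one outer OH left free.

Step 10
Reactants: 19 2-hydroxy-4-methoxy-6-propylbenzoic acid; 24 2,2-diphenyl-6-pentyl-1,3-benzodioxol-4-ol
Product: 26 2,2-diphenyl-6-pentyl-1,3-benzodioxol-4-yl 2-hydroxy-4-methoxy-6-propylbenzoate, via mixed anhydride 25 (not isolated)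
Conditions: (CF3CO)2O, toluene, 0 °C to rt; aq. NaHCO3 wash
Reagents that add atoms: trifluoroacetic anhydride, O=C(OC(=O)C(F)(F)F)C(F)(F)F (CF3CO of 25 only)
Why: In this depside esterification through a mixed trifluoroacetic anhydride the electron-rich, doubly ortho-substituted acid is activated as the acylium-like 25, which acylates the only free OH of 24, while the chelated 2-OH of ring A stays out and the water-free medium spares the ketal.

Step 11
Reactants: 26 2,2-diphenyl-6-pentyl-1,3-benzodioxol-4-yl 2-hydroxy-4-methoxy-6-propylbenzoate
Product: 27 peruvinide C (2,3-dihydroxy-5-pentylphenyl 2-hydroxy-4-methoxy-6-propylbenzoate)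
Conditions: H2 (1 atm), 20% Pd(OH)2/C, THF, rt
Reagents that add atoms: none
Why: Hydrogenolysis of the two doubly benzylic C–O bonds of the diphenylmethylene ketal releases the catechol under neutral conditions, so the hindered aryl ester should be neither cleaved nor moved to the neighbouring OH.

Compound list
1 | hexan-2-one | CCCCC(C)=O | starting material
2 | glyoxylic acid | O=CC(=O)O | starting material
3 | 3-acetyl-2-hydroxyhexanoic acid (racemic diastereomer mixture) | CCCC(C(C)=O)C(O)C(=O)O | intermediate
4 | (E)-3-acetylhex-2-enoic acid | CCC/C(C(C)=O)=C\C(=O)O | intermediate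
5 | benzyl bromide | BrCc1ccccc1 | starting material
6 | benzyl (E)-3-acetylhex-2-enoate | CCC/C(C(C)=O)=C\C(=O)OCc1ccccc1 | intermediate
7 | lithium (3E)-5-(benzyloxy)-5-oxo-3-propylpenta-1,3-dien-2-olate | [Li+].C=C([O-])/C(CCC)=C/C(=O)OCc1ccccc1 | intermediate
8 | benzyl (E)-3-(4,4,4-trifluoro-3-oxobutanoyl)hex-2-enoate | CCC/C(C(=O)CC(=O)C(F)(F)F)=C\C(=O)OCc1ccccc1 | intermediate
9 | benzyl (E)-3-(diazoacetyl)hex-2-enoate | CCC/C(C(=O)C=[N+]=[N-])=C\C(=O)OCc1ccccc1 | intermediate
10 | chloroacetaldehyde dimethyl acetal | COC(CCl)OC | starting material
11 | 1-chloro-2-methoxyethene (E/Z mixture) | COC=CCl | intermediate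
12 | sodium methoxyacetylide | [Na+].[C-]#COC | intermediate
13 | methoxyacetylene | COC#C | intermediate
14 | benzyl (2E)-5-oxo-3-propylpenta-2,4-dienoate (vinylketene) | CCC/C(C=C=O)=C\C(=O)OCc1ccccc1 | intermediate
15 | benzyl (E)-3-(2-methoxy-4-oxocyclobut-2-en-1-yl)hex-2-enoate (racemic) | CCC/C(C1C(=O)C=C1OC)=C\C(=O)OCc1ccccc1 | intermediate
16 | benzyl (2E,4E)-5-methoxy-7-oxo-3-propylhepta-2,4,6-trienoate (dienylketene) | O=C=C/C(OC)=C\C(CCC)=C\C(=O)OCc1ccccc1 | intermediate
17 | benzyl 4-methoxy-2-oxo-6-propylcyclohexa-3,5-diene-1-carboxylate (racemic) | CCCC1=CC(OC)=CC(=O)C1C(=O)OCc1ccccc1 | intermediate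
18 | benzyl 2-hydroxy-4-methoxy-6-propylbenzoate | CCCc1cc(OC)cc(O)c1C(=O)OCc1ccccc1 | intermediate
19 | 2-hydroxy-4-methoxy-6-propylbenzoic acid | CCCc1cc(OC)cc(O)c1C(=O)O | intermediate
20 | 5-bromo-1,2,3-trimethoxybenzene | COc1cc(Br)cc(OC)c1OC | starting material
21 | pentylmagnesium bromide | CCCCC[Mg]Br | starting material
22 | 1,2,3-trimethoxy-5-pentylbenzene | CCCCCc1cc(OC)c(OC)c(OC)c1 | intermediate
23 | 5-pentylbenzene-1,2,3-triol | CCCCCc1cc(O)c(O)c(O)c1 | intermediate
24 | 2,2-diphenyl-6-pentyl-1,3-benzodioxol-4-ol | CCCCCc1cc(O)c2c(c1)OC(c1ccccc1)(c1ccccc1)O2 | intermediate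
25 | 2-hydroxy-4-methoxy-6-propylbenzoic trifluoroacetic anhydride | CCCc1cc(OC)cc(O)c1C(=O)OC(=O)C(F)(F)F | intermediate
26 | 2,2-diphenyl-6-pentyl-1,3-benzodioxol-4-yl 2-hydroxy-4-methoxy-6-propylbenzoate | CCCCCc1cc(OC(=O)c2c(O)cc(OC)cc2CCC)c2c(c1)OC(c1ccccc1)(c1ccccc1)O2 | intermediate
27 | peruvinide C | CCCCCc1cc(O)c(O)c(OC(=O)c2c(O)cc(OC)cc2CCC)c1 | target

Total step count: 11.
Longest linear sequence: 7 steps (1, 2, 3, 5, 6, 10, 11).

Steps most likely to fail

Step 5.
- What may go wrong:
  - Light may isomerise the acceptor alkene from E to Z before or after the Wolff shift.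
  - The diazo group may add as a dipole to the activated alkene of a second molecule.
  - The electron-poor ketene may dimerise.
  - The vinylketene may be captured directly in a [4+2] sense.
  - The volatile alkyne may be lost.
- Fallback: ring A is not built but taken from a resorcinol. The fallback sets out from benzyl bromide 5 and comes back at 18. Purchased 5-propylbenzene-1,3-diol is carboxylated next to an OH with methyl magnesium carbonate (MeOMgOCO2Me, DMF, 120 °C, Kolbe–Schmitt type) to 2,4-dihydroxy-6-propylbenzoic acid F1. Its carboxylate is alkylated with 5 (KHCO3, DMF) to benzyl 2,4-dihydroxy-6-propylbenzoate F2. MeI (1 equiv) and K2CO3 in acetone should then methylate only the 4-OH, because the 2-OH is tied up in a hydrogen bond to the ester, and this gives 18.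

Step 3.
- What may go wrong:
  - A γ-proton may be removed from the propyl CH2, which lies cis to the ester.
  - The enolate may undergo Michael-type self-condensation with unreacted acceptor alkene.
- Fallback: the alkene is made last, after the diazo group. The fallback sets out from glyoxylic acid 2 and benzyl bromide 5 and comes back at 9.
  - 2 and 5 (KHCO3, DMF, then azeotropic drying) give benzyl glyoxylate F3.
  - Purchased triethyl 2-phosphonopentanoate is saponified (NaOH, aq. EtOH) to 2-(diethoxyphosphoryl)pentanoic acid F4.
  - F4 is converted with (COCl)2 and cat. DMF into 2-(diethoxyphosphoryl)pentanoyl chloride F5.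
  - F5 is used to acylate CH2N2 (Et2O, 0 °C; no alkene is present to take up the dipole), giving diethyl (1-diazo-2-oxohexan-3-yl)phosphonate F6.
  - Horner–Wadsworth–Emmons olefination of F3 with F6 (LiCl, i-Pr2NEt, MeCN, rt) should give 9 with acyl and ester trans. Any Z isomer would be removed by chromatography.

Step 10.
- What may go wrong:
  - The liberated CF3CO2H may open the diphenylmethylene ketal.
  - The electron-rich ring B may be C-acylated.
  - Acyl transfer to the flanked OH may be sluggish.
- Fallback: neutral photochemical acyl transfer. The fallback sets out from acid 19 and comes back at 26. Treating 19 with acetone, (CF3CO)2O and CF3CO2H (0 °C to rt) gives 7-methoxy-2,2-dimethyl-5-propyl-4H-1,3-benzodioxin-4-one F7. Irradiation at 300 nm in CH2Cl2 in the presence of 24 expels acetone and gives the quinoketene 3-methoxy-6-(oxomethylidene)-5-propylcyclohexa-2,4-dien-1-one F8. The free OH of 24 captures F8 to give 26 without acid or base.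

Further compounds
F1 | step 5 | 2,4-dihydroxy-6-propylbenzoic acid | CCCc1cc(O)cc(O)c1C(=O)O
F2 | step 5 | benzyl 2,4-dihydroxy-6-propylbenzoate | CCCc1cc(O)cc(O)c1C(=O)OCc1ccccc1
F3 | step 3 | benzyl glyoxylate | O=CC(=O)OCc1ccccc1
F4 | step 3 | 2-(diethoxyphosphoryl)pentanoic acid (racemic) | CCCC(C(=O)O)P(=O)(OCC)OCC
F5 | step 3 | 2-(diethoxyphosphoryl)pentanoyl chloride (racemic) | CCCC(C(=O)Cl)P(=O)(OCC)OCC
F6 | step 3 | diethyl (1-diazo-2-oxohexan-3-yl)phosphonate (racemic) | CCCC(C(=O)C=[N+]=[N-])P(=O)(OCC)OCC
F7 | step 10 | 7-methoxy-2,2-dimethyl-5-propyl-4H-1,3-benzodioxin-4-one | CCCc1cc(OC)cc2OC(C)(C)OC(=O)c12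
F8 | step 10 | 3-methoxy-6-(oxomethylidene)-5-propylcyclohexa-2,4-dien-1-one | O=C=C1C(=O)C=C(OC)C=C1CCC
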